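The route rests on disconnecting the C2–C3 bond of the dihydrofuran ring (O1–C2–C3–C3a–C7a). C3, a benzylic carbinol carbon, is taken back to an aryl aldehyde and the C2 isopropenyl group to an acetyl group, so that one proline-catalysed intramolecular aldol reaction closes the ring and sets both oxygen-bearing stereocentres, cis, in a single operation. Its precursor is an achiral 2-(2-oxopropoxy)benzaldehyde with bromine at the later C5 as a placeholder for the aryl acetyl group. The trans arrangement of the target is reached at the end, where the C3 ester is formed with inversion by a Mitsunobu reaction with the (Z)-acid.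

Key step: step 3

Remark: the absolute sense of induction in step 3 is assigned from the acid-directed enamine transition-state model of proline catalysis; should it prove opposite, (R)-proline would be used in the same step and nothing else changes.

Step 1
Reactants: 1 2-hydroxy-4-methoxybenzaldehyde
Product: 2 5-bromo-2-hydroxy-4-methoxybenzaldehyde
Conditions: Br2 (1.05 equiv), CH2Cl2, 0 °C to rt
Reagents that add atoms: bromine, BrBr
Why: Electrophilic aromatic bromination should occur at C5, para to the strongly activating hydroxyl and ortho to the methoxy group, because the only other doubly activated position (C3) lies between the two oxygen substituents and is hindered.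

Step 2
Reactants: 2 5-bromo-2-hydroxy-4-methoxybenzaldehyde; 3 chloroacetone
Product: 4 5-bromo-4-methoxy-2-(2-oxopropoxy)benzaldehyde
Conditions: K2CO3 (1.5 equiv), DMF, rt
Reagents that add atoms: none
Why: Williamson ether synthesis in which the phenoxide displaces chloride from the activated α-chloro ketone; a carbonate base at room temperature is chosen because heating with base would drive the product on to the achiral 2-acetylbenzofuran by aldol condensation.

Step 3
Reactants: 4 5-bromo-4-methoxy-2-(2-oxopropoxy)benzaldehyde
Product: 5 1-[(2S,3R)-5-bromo-3-hydroxy-6-methoxy-2,3-dihydro-1-benzofuran-2-yl]ethan-1-one (cis)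
Conditions: (S)-proline (30 mol%), DMF, rt; pH 7 phosphate buffer work-up
Reagents that add atoms: none
Why: (S)-Proline condenses with the ketone of 4, and the enamine formed toward the oxygen-bearing methylene adds through its nucleophilic carbon (future C2) to the ortho formyl carbon (future C3) while the carboxylic acid of the catalyst hydrogen-bonds the aldehyde oxygen; hydrolysis of the iminium ion then releases 5 and the catalyst. The closest known reaction type is the proline-catalysed intramolecular enamine aldol reaction (Hajos–Parrish type) in its enolexo form, which is documented for 2-(2-oxoalkoxy)benzaldehydes and gives cis-2-acyl-3-hydroxy-2,3-dihydrobenzofurans. The dihydrofuran ring closes in the 5-(enolexo)-exo-trig mode. C3 is controlled by the catalyst, whose acid group holds the aldehyde oxygen on the side of the enamine nitrogen so that one aldehyde face is presented, and C2 is controlled by the E geometry of the enamine (aryloxy group trans to nitrogen) and by attack on its acid-bearing face; the same hydrogen-bonded arrangement places acyl group and hydroxyl cis, and with (S)-proline the model predicts 2S,3R. The step needs regioselective use of the ketone and must stop before dehydration: the aldehyde cannot enolise and the methyl-side enamine could only close a seven-membered ring, the bromine keeps a second ketone out of the substrate, and the weakly acidic, base-free medium at room temperature with a buffered work-up should keep C2 from epimerising and the ketol from aromatising to the 2-acetylbenzofuran.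

Step 4
Reactants: 5 1-[(2S,3R)-5-bromo-3-hydroxy-6-methoxy-2,3-dihydro-1-benzofuran-2-yl]ethan-1-one
Product: 6 1-[(2S,3R)-5-bromo-3-{[tert-butyl(dimethyl)silyl]oxy}-6-methoxy-2,3-dihydro-1-benzofuran-2-yl]ethan-1-one
Conditions: TBSOTf (1.2 equiv), 2,6-lutidine (2 equiv), CH2Cl2, −78 °C
Reagents that add atoms: tert-butyldimethylsilyl trifluoromethanesulfonate, CC(C)(C)[Si](C)(C)OS(=O)(=O)C(F)(F)F
Why: Silyl ether formation with the silyl triflate and a hindered pyridine base is fast at −78 °C, should not enolise the ketone, and blocks retro-aldol cleavage and loss of water in the following thermal steps, both stereocentres being untouched.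

Step 5
Reactants: 6 1-[(2S,3R)-5-bromo-3-{[tert-butyl(dimethyl)silyl]oxy}-6-methoxy-2,3-dihydro-1-benzofuran-2-yl]ethan-1-one; 7 tributyl(1-ethoxyethenyl)stannane
Product: 8 1-[(2S,3R)-3-{[tert-butyl(dimethyl)silyl]oxy}-5-(1-ethoxyethenyl)-6-methoxy-2,3-dihydro-1-benzofuran-2-yl]ethan-1-one
Conditions: Pd(PPh3)4 (5 mol%), toluene, 100 °C; aqueous KF work-up; Et3N-deactivated silica
Reagents that add atoms: none
Why: Stille coupling, in which zerovalent palladium inserts into the only C–Br bond and the 1-ethoxyvinyl group is transferred from tin under neutral conditions that leave the enolisable ketone and C2 alone; the coupling is placed before the methylenation so that zerovalent palladium never meets the allylic aryl ether of the later isopropenyl compounds, and the enol ether is kept as a masked acetyl group so that one ketone only is present in step 6.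

Step 6
Reactants: 8 1-[(2S,3R)-3-{[tert-butyl(dimethyl)silyl]oxy}-5-(1-ethoxyethenyl)-6-methoxy-2,3-dihydro-1-benzofuran-2-yl]ethan-1-one
Product: 10 1-[(2R,3R)-3-{[tert-butyl(dimethyl)silyl]oxy}-6-methoxy-2-(prop-1-en-2-yl)-2,3-dihydro-1-benzofuran-5-yl]ethan-1-one, via isopropenyl enol ether 9 (not isolated)
Conditions: Cp2TiMe2 (2.5 equiv), toluene, 65 °C, dark; then 0.1 M HCl, THF, 0 °C
Reagents that add atoms: dimethyltitanocene, C[Ti](C)(C1C=CC=C1)C1C=CC=C1; water, O
Why: Petasis methylenation, in which Cp2Ti=CH2 formed on heating converts the ketone into the isopropenyl group by a non-basic oxatitanacyclobutane pathway that should neither epimerise C2 (whose descriptor changes from S to R by the priority rules only) nor eliminate silanol, while the aryl enol ether is inert to the reagent and is then hydrolysed to the acetyl group by brief treatment with dilute acid that the silyl ether and the isopropenyl group tolerate.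

Step 7
Reactants: 10 1-[(2R,3R)-3-{[tert-butyl(dimethyl)silyl]oxy}-6-methoxy-2-(prop-1-en-2-yl)-2,3-dihydro-1-benzofuran-5-yl]ethan-1-one
Product: 11 1-[(2R,3R)-3-hydroxy-6-methoxy-2-(prop-1-en-2-yl)-2,3-dihydro-1-benzofuran-5-yl]ethan-1-one (cis)
Conditions: TBAF (1.2 equiv), AcOH (1.2 equiv), THF, 0 °C to rt
Reagents that add atoms: none
Why: Fluoride-induced cleavage of the silyl ether (Si–F bond formation), buffered with acetic acid so that the ionisation-prone benzylic alcohol sees neither strong base nor acid; no stereocentre is touched.

Step 8
Reactants: 12 (E)-but-2-enal (crotonaldehyde)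
Product: 13 (Z)-2-iodobut-2-enal
Conditions: I2 (1.5 equiv), K2CO3 (1.2 equiv), 4-(dimethylamino)pyridine (0.2 equiv), THF/H2O 1:1, rt
Reagents that add atoms: iodine, II
Why: Amine-catalysed α-iodination of an enal (conjugate addition of the pyridine, iodination of the enolate, elimination of the amine, as in a Morita–Baylis–Hillman sequence) should give the thermodynamically preferred Z isomer, in which iodine is cis to the methyl group and the formyl group trans to it.

Step 9
Reactants: 13 (Z)-2-iodobut-2-enal
Product: 14 (Z)-2-iodobut-2-en-1-ol
Conditions: NaBH4, CeCl3·7H2O, MeOH, 0 °C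
Reagents that add atoms: none
Why: Luche reduction delivers hydride to the carbonyl carbon only, so the C–I bond and the alkene geometry set in step 8 should be retained.

Step 10
Reactants: 14 (Z)-2-iodobut-2-en-1-ol
Product: 16 (Z)-2-(hydroxymethyl)but-2-enoic acid, via dilithio alkoxide 15 (not isolated)
Conditions: t-BuLi (3.1 equiv), Et2O, −78 °C; CO2 (gas), −78 °C to 0 °C; then 1 M HCl
Reagents that add atoms: carbon dioxide, O=C=O
Why: Iodine–lithium exchange followed by carboxylation: tert-butyllithium first deprotonates the hydroxyl and then exchanges iodine for lithium with retention, giving a vinyllithium that is configurationally stable at −78 °C and is carboxylated with retention, so that the carboxyl group ends up cis to the methyl group (Z acid).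

Step 11
Reactants: 16 (Z)-2-(hydroxymethyl)but-2-enoic acid
Product: 18 (Z)-2-[(acetyloxy)methyl]but-2-enoic acid, via mixed acetic anhydride 17 (not isolated)
Conditions: Ac2O (2.5 equiv), pyridine, 0 °C to rt; then H2O, THF, rt
Reagents that add atoms: acetic anhydride, CC(=O)OC(C)=O
Why: O-Acetylation of the primary allylic alcohol with acetic anhydride in pyridine; the mixed anhydride that forms at the carboxyl group is cleaved by water at its unhindered acetyl carbonyl during the quench, and no strongly nucleophilic acylation catalyst is used so that conjugate addition to the Z alkene, and with it isomerisation, is avoided.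

Step 12
Reactants: 11 1-[(2R,3R)-3-hydroxy-6-methoxy-2-(prop-1-en-2-yl)-2,3-dihydro-1-benzofuran-5-yl]ethan-1-one; 18 (Z)-2-[(acetyloxy)methyl]but-2-enoic acid
Product: 19 (2R,3S)-5-acetyl-6-methoxy-2-(prop-1-en-2-yl)-2,3-dihydro-1-benzofuran-3-yl (2Z)-2-[(acetyloxy)methyl]but-2-enoate (CNP0221694.1)
Conditions: PPh3 (1.5 equiv), diisopropyl azodicarboxylate (1.6 equiv), toluene, −20 °C to rt (betaine pre-formed, then 18, then 11)
Reagents that add atoms: none
Why: Mitsunobu reaction, in which the alcohol is activated as an alkoxyphosphonium ion and displaced by the carboxylate of 18 from the face of C3 anti to the C2 isopropenyl group, so that C3 is inverted from R to S and the trans ester should result; since the acid acts as a nucleophile and is never converted into an acylating agent, its Z alkene and allylic acetate are not exposed to isomerisation by conjugate addition, and pre-forming the betaine with a slight excess of the azodicarboxylate leaves no free phosphine to attack the allylic acetate.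

Compound list
1 | 2-hydroxy-4-methoxybenzaldehyde | COc1ccc(C=O)c(O)c1 | starting material
2 | 5-bromo-2-hydroxy-4-methoxybenzaldehyde | COc1cc(O)c(C=O)cc1Br | intermediate
3 | chloroacetone | CC(=O)CCl | starting material
4 | 5-bromo-4-methoxy-2-(2-oxopropoxy)benzaldehyde | CC(=O)COc1cc(OC)c(Br)cc1C=O | intermediate
5 | 1-[(2S,3R)-5-bromo-3-hydroxy-6-methoxy-2,3-dihydro-1-benzofuran-2-yl]ethan-1-one (cis) | CC(=O)[C@H]1Oc2cc(OC)c(Br)cc2[C@H]1O | intermediate
6 | 1-[(2S,3R)-5-bromo-3-{[tert-butyl(dimethyl)silyl]oxy}-6-methoxy-2,3-dihydro-1-benzofuran-2-yl]ethan-1-one | CC(=O)[C@H]1Oc2cc(OC)c(Br)cc2[C@H]1O[Si](C)(C)C(C)(C)C | intermediate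
7 | tributyl(1-ethoxyethenyl)stannane | C=C(OCC)[Sn](CCCC)(CCCC)CCCC | starting material
8 | 1-[(2S,3R)-3-{[tert-butyl(dimethyl)silyl]oxy}-5-(1-ethoxyethenyl)-6-methoxy-2,3-dihydro-1-benzofuran-2-yl]ethan-1-one | CC(=O)[C@H]1Oc2cc(OC)c(C(=C)OCC)cc2[C@H]1O[Si](C)(C)C(C)(C)C | intermediate
9 | tert-butyl{[(2R,3R)-5-(1-ethoxyethenyl)-6-methoxy-2-(prop-1-en-2-yl)-2,3-dihydro-1-benzofuran-3-yl]oxy}dimethylsilane | C=C(C)[C@H]1Oc2cc(OC)c(C(=C)OCC)cc2[C@H]1O[Si](C)(C)C(C)(C)C | intermediate (not isolated)
10 | 1-[(2R,3R)-3-{[tert-butyl(dimethyl)silyl]oxy}-6-methoxy-2-(prop-1-en-2-yl)-2,3-dihydro-1-benzofuran-5-yl]ethan-1-one | C=C(C)[C@H]1Oc2cc(OC)c(C(C)=O)cc2[C@H]1O[Si](C)(C)C(C)(C)C | intermediate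
11 | 1-[(2R,3R)-3-hydroxy-6-methoxy-2-(prop-1-en-2-yl)-2,3-dihydro-1-benzofuran-5-yl]ethan-1-one (cis) | C=C(C)[C@H]1Oc2cc(OC)c(C(C)=O)cc2[C@H]1O | intermediate
12 | (E)-but-2-enal (crotonaldehyde) | C/C=C/C=O | starting material
13 | (Z)-2-iodobut-2-enal | C/C=C(\I)C=O | intermediate
14 | (Z)-2-iodobut-2-en-1-ol | C/C=C(\I)CO | intermediate
15 | lithium (2E)-2-lithiobut-2-en-1-olate (C–Li cis to the methyl group; E by the priority rules only) | C/C=C(\[Li])CO[Li] | intermediate (not isolated)
16 | (Z)-2-(hydroxymethyl)but-2-enoic acid | C/C=C(\C(=O)O)CO | intermediate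
17 | acetic (Z)-2-[(acetyloxy)methyl]but-2-enoic anhydride | C/C=C(\C(=O)OC(C)=O)COC(C)=O | intermediate (not isolated)
18 | (Z)-2-[(acetyloxy)methyl]but-2-enoic acid | C/C=C(\C(=O)O)COC(C)=O | intermediate
19 | (2R,3S)-5-acetyl-6-methoxy-2-(prop-1-en-2-yl)-2,3-dihydro-1-benzofuran-3-yl (2Z)-2-[(acetyloxy)methyl]but-2-enoate | C=C(C)[C@H]1Oc2cc(OC)c(C(C)=O)cc2[C@@H]1OC(=O)/C(=C\C)COC(C)=O | target

Total step count: 12. Longest linear sequence: 8 steps (steps 1 to 7, then step 12, from 1); the acid 18 is made in 4 steps (8 to 11) and joined in step 12.

Steps most likely to fail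

Step 3. The two aldehyde faces may be discriminated too weakly in the hydrogen-bonded transition state, or enantiomeric purity may erode through retro-aldol cleavage and re-closure, and prolonged exposure may let the ketol lose water toward the aromatic system. The fallback replaces catalyst control by a kinetic resolution; it sets out from 4 and comes back at 5. Closure of 4 with racemic proline under the same mild conditions should give the cis ketol as the racemate, that is 5 together with its enantiomer 1-[(2R,3S)-5-bromo-3-hydroxy-6-methoxy-2,3-dihydro-1-benzofuran-2-yl]ethan-1-one F1. Lipase-catalysed acylation (Candida antarctica lipase B, vinyl acetate, tert-butyl methyl ether, 30 °C) is then expected, by the usual empirical size rule for secondary alcohols with the aryl group as the large substituent, to acetylate the 3S enantiomer to (2R,3S)-2-acetyl-5-bromo-6-methoxy-2,3-dihydro-1-benzofuran-3-yl acetate F2. Unreacted 5 would be separated by chromatography and taken into step 4.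

Step 12. The alkoxyphosphonium ion at the electron-rich benzylic C3 may lose the C2 proton (elimination toward the aromatic benzofuran) or ionise faster than the bulky α-branched carboxylate can displace it, or acyl transfer may deliver the ester with retention. The fallback separates inversion from ester formation; it sets out from 11 and comes back at 19. A Mitsunobu inversion with the more acidic, unhindered 4-nitrobenzoic acid (PPh3, diisopropyl azodicarboxylate, toluene) should give (2R,3S)-5-acetyl-6-methoxy-2-(prop-1-en-2-yl)-2,3-dihydro-1-benzofuran-3-yl 4-nitrobenzoate F3, and methanolysis (K2CO3, MeOH, 0 °C) the trans alcohol 1-[(2R,3S)-3-hydroxy-6-methoxy-2-(prop-1-en-2-yl)-2,3-dihydro-1-benzofuran-5-yl]ethan-1-one F4. Acid 18 would be converted with 2,4,6-trichlorobenzoyl chloride and Et3N in toluene into the mixed anhydride (Z)-2-[(acetyloxy)methyl]but-2-enoic 2,4,6-trichlorobenzoic anhydride F5. F5 would then acylate F4 in warm toluene without a nucleophilic amine catalyst (Yamaguchi esterification, retention at C3), giving 19.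

Step 6. Carbene transfer to a ketone crowded by the cis silyloxy group may be slow, leaving time for enolisation toward C2 (epimerisation, loss of silanol) or for partial unmasking of the enol ether before the ketone has reacted. The fallback is a Peterson olefination; it sets out from 8 and comes back at 10. Addition of Me3SiCH2MgCl in the presence of anhydrous CeCl3 (THF, −78 °C), a non-basic carbonyl addition, should give 2-[(2S,3R)-3-{[tert-butyl(dimethyl)silyl]oxy}-5-(1-ethoxyethenyl)-6-methoxy-2,3-dihydro-1-benzofuran-2-yl]-1-(trimethylsilyl)propan-2-ol F6 as a mixture of carbinol epimers. Catalytic p-toluenesulfonic acid in wet THF should then eliminate trimethylsilanol from this tertiary β-hydroxysilane and hydrolyse the enol ether in the same operation, giving 10.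

Further compounds
F1 | step 3 | 1-[(2R,3S)-5-bromo-3-hydroxy-6-methoxy-2,3-dihydro-1-benzofuran-2-yl]ethan-1-one (enantiomer of 5, formed with 5 as the racemate) | CC(=O)[C@@H]1Oc2cc(OC)c(Br)cc2[C@@H]1O
F2 | step 3 | (2R,3S)-2-acetyl-5-bromo-6-methoxy-2,3-dihydro-1-benzofuran-3-yl acetate | CC(=O)[C@@H]1Oc2cc(OC)c(Br)cc2[C@@H]1OC(C)=O
F3 | step 12 | (2R,3S)-5-acetyl-6-methoxy-2-(prop-1-en-2-yl)-2,3-dihydro-1-benzofuran-3-yl 4-nitrobenzoate | C=C(C)[C@H]1Oc2cc(OC)c(C(C)=O)cc2[C@@H]1OC(=O)c1ccc(cc1)[N+](=O)[O-]
F4 | step 12 | 1-[(2R,3S)-3-hydroxy-6-methoxy-2-(prop-1-en-2-yl)-2,3-dihydro-1-benzofuran-5-yl]ethan-1-one (trans) | C=C(C)[C@H]1Oc2cc(OC)c(C(C)=O)cc2[C@@H]1O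
F5 | step 12 | (Z)-2-[(acetyloxy)methyl]but-2-enoic 2,4,6-trichlorobenzoic anhydride | C/C=C(\C(=O)OC(=O)c1c(Cl)cc(Cl)cc1Cl)COC(C)=O
F6 | step 6 | 2-[(2S,3R)-3-{[tert-butyl(dimethyl)silyl]oxy}-5-(1-ethoxyethenyl)-6-methoxy-2,3-dihydro-1-benzofuran-2-yl]-1-(trimethylsilyl)propan-2-ol (both epimers at the carbinol carbon) | C[Si](C)(C)CC(C)(O)[C@H]1Oc2cc(OC)c(C(=C)OCC)cc2[C@H]1O[Si](C)(C)C(C)(C)C
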